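**Retrosynthetic overview**
- The C2–C1' bond is cut to give 5,6-dimethoxychromone (C2–H) and 2,3,6-trimethoxybenzoic acid. They are joined by a Pd(II)-catalysed decarboxylative oxidative Heck arylation, in which CO2 is a traceless activating group and the flavone oxidation level is delivered in the same operation.
- Enabling feature: C1' of the B ring lies between the methoxy-bearing carbons C2' and C6'. This makes that C–H the lithiation site of 1,2,4-trimethoxybenzene and makes the derived acid prone to ipso-decarboxylative palladation. The C2=C3 bond of the pyran-4-one ring is a vinylogous ester (C2 is β to C4=O and bound to O1) and accepts the aryl group at C2.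
- The chromone comes from the enaminone of a 6'-O-MOM-2',3'-dimethoxyacetophenone, made by directed ortho-metalation and acetylation of the MOM ether of 3,4-dimethoxyphenol at the carbon between the two oxygens.
- Ring order: both benzene rings are bought (A ring as 3,4-dimethoxyphenol, B ring as 1,2,4-trimethoxybenzene). The pyranone ring is closed in step 3 (O1–C2), and the B ring is attached last.

Key step: step 5

Remark: the target has no stereocentre and the C2–C1' axis should not be configurationally stable, so it is a single achiral species and no stereocontrol is needed.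

**Step 1**
Reactants: 1 3,4-dimethoxyphenol
Product: 3 4-(methoxymethoxy)-1,2-dimethoxybenzene, via sodium 3,4-dimethoxyphenoxide 2 (not isolated)
Conditions: NaH, THF, 0 °C; then MOMCl, 0 °C → rt
Reagents that add atoms: chloromethyl methyl ether (MOMCl), COCCl
Why: O-alkylation of the phenoxide (Williamson ether synthesis) should install a MOM group that is a strong ortho-director for step 2 and is cleaved by the acid used in step 3.

**Step 2**
Reactants: 3 4-(methoxymethoxy)-1,2-dimethoxybenzene
Product: 6 1-[6-(methoxymethoxy)-2,3-dimethoxyphenyl]ethan-1-one, via aryllithium 4 (not isolated), via lithium hemiaminal alkoxide 5 (not isolated)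
Conditions: n-BuLi, THF, −20 → 0 °C; then MeC(O)N(OMe)Me, −78 → 0 °C; H2O
Reagents that add atoms: N-methoxy-N-methylacetamide, CC(=O)N(C)OC
Why: Directed ortho-metalation should occur at the one C–H flanked by OMOM and OMe (cooperative direction), and Weinreb amide acylation stops at the ketone because the chelated adduct 5 survives until the quench.

**Step 3**
Reactants: 6 1-[6-(methoxymethoxy)-2,3-dimethoxyphenyl]ethan-1-one
Product: 9 5,6-dimethoxy-4H-chromen-4-one, via MOM enaminone 7 (not isolated), via free-phenol enaminone 8 (not isolated)
Conditions: DMF-DMA, toluene, 100 °C; evaporate; then HCl (1.25 M in MeOH), 50 °C; aq. NaHCO3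
Reagents that add atoms: N,N-dimethylformamide dimethyl acetal (DMF-DMA), COC(OC)N(C)C
Why: Condensation of the methyl ketone with the amide acetal gives the enaminone, and acid then removes the MOM group and closes the pyranone ring by 6-endo-trig attack of the phenol oxygen on the β-carbon followed by loss of dimethylamine (enaminone chromone synthesis).

**Step 4**
Reactants: 10 1,2,4-trimethoxybenzene
Product: 13 2,3,6-trimethoxybenzoic acid, via (2,3,6-trimethoxyphenyl)lithium 11 (not isolated), via lithium 2,3,6-trimethoxybenzoate 12 (not isolated)
Conditions: n-BuLi, THF, 0 °C → rt; then CO2, −78 °C → rt; aq. HCl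
Reagents that add atoms: carbon dioxide, O=C=O
Why: Directed ortho-metalation should take place at C3–H, the only position flanked by two methoxy groups and so the most acidic, and carboxylation of the aryllithium puts the carboxyl group exactly on the future C1'.

**Step 5**
Reactants: 9 5,6-dimethoxy-4H-chromen-4-one; 13 2,3,6-trimethoxybenzoic acid (2.5 equiv, added in portions)
Product: 16 5,6-dimethoxy-2-(2,3,6-trimethoxyphenyl)-4H-chromen-4-one (5,6,2',3',6'-pentamethoxyflavone), via arylpalladium(II) trifluoroacetate 14 (not isolated), via C3-palladated flavanone 15 (not isolated)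
Conditions: Pd(O2CCF3)2 (20 mol %), Ag2CO3 (3 equiv), DMSO–DMF (1:20), 120 °C
Reagents that add atoms: none
Why: Proposed new method: carboxylate exchange of 13 on Pd(II) and ipso-decarboxylation, which the two ortho-methoxy groups at C2' and C6' make unusually easy, should give arylpalladium(II) species 14, which inserts the C2=C3 bond of 9 with the aryl group going to C2 and Pd to C3 (15); equilibration of 15 through its O-bound enolate then allows syn β-hydride elimination of H–C2 to release flavone 16, and Ag(I) returns Pd(0) to Pd(II). The closest known reaction types are the Pd(II)/Ag2CO3 decarboxylative Heck olefination of di-ortho-substituted electron-rich benzoic acids with acrylates, styrenes and cycloalkenones, and the oxidative Heck C2-arylation of chromones by arylpalladium(II) species made from arylboronic acids; only the pairing of a benzoic acid with a chromone is untested. No ring is closed, and the only stereocentres (C2 and C3 of 15) are transient and are erased by the elimination. Two site selectivities are needed: on the B ring the ipso position of the carboxyl group fixes the bond at the carbon between two methoxy groups, where electrophilic palladation or oxidative arylation of 1,2,4-trimethoxybenzene would not go (these favour C5), and on the chromone the vinylogous-ester polarization of C2=C3 sends the aryl group to C2. If 15 is protonated instead of eliminating, the resulting flavanone should be dehydrogenated to 16 by the same Pd(II)/DMSO/Ag(I) system, so both fates of the enolate converge.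

**Compound list**
1 | 3,4-dimethoxyphenol | COc1ccc(O)cc1OC | starting material
2 | sodium 3,4-dimethoxyphenoxide | COc1ccc([O-])cc1OC.[Na+] | intermediate
3 | 4-(methoxymethoxy)-1,2-dimethoxybenzene | COCOc1ccc(OC)c(OC)c1 | intermediate
4 | [6-(methoxymethoxy)-2,3-dimethoxyphenyl]lithium | [Li]c1c(OCOC)ccc(OC)c1OC | intermediate
5 | lithium 1-[6-(methoxymethoxy)-2,3-dimethoxyphenyl]-1-[methoxy(methyl)amino]ethan-1-olate (racemic) | CC(O[Li])(N(C)OC)c1c(OCOC)ccc(OC)c1OC | intermediate
6 | 1-[6-(methoxymethoxy)-2,3-dimethoxyphenyl]ethan-1-one | CC(=O)c1c(OCOC)ccc(OC)c1OC | intermediate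
7 | (E)-3-(dimethylamino)-1-[6-(methoxymethoxy)-2,3-dimethoxyphenyl]prop-2-en-1-one | CN(C)/C=C/C(=O)c1c(OCOC)ccc(OC)c1OC | intermediate
8 | (E)-3-(dimethylamino)-1-(6-hydroxy-2,3-dimethoxyphenyl)prop-2-en-1-one | CN(C)/C=C/C(=O)c1c(O)ccc(OC)c1OC | intermediate
9 | 5,6-dimethoxy-4H-chromen-4-one | COc1ccc2occc(=O)c2c1OC | intermediate
10 | 1,2,4-trimethoxybenzene | COc1ccc(OC)c(OC)c1 | starting material
11 | (2,3,6-trimethoxyphenyl)lithium | [Li]c1c(OC)ccc(OC)c1OC | intermediate
12 | lithium 2,3,6-trimethoxybenzoate | [Li+].[O-]C(=O)c1c(OC)ccc(OC)c1OC | intermediate
13 | 2,3,6-trimethoxybenzoic acid | OC(=O)c1c(OC)ccc(OC)c1OC | intermediate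
14 | (2,3,6-trimethoxyphenyl)palladium(II) trifluoroacetate (DMSO ligands omitted) | O=C(O[Pd]c1c(OC)ccc(OC)c1OC)C(F)(F)F | intermediate
15 | [5,6-dimethoxy-4-oxo-2-(2,3,6-trimethoxyphenyl)chroman-3-yl]palladium(II) trifluoroacetate (racemic, cis from syn-insertion, drawn without descriptors because it equilibrates through the O-bound enolate) | COc1ccc2OC(c3c(OC)ccc(OC)c3OC)C([Pd]OC(=O)C(F)(F)F)C(=O)c2c1OC | intermediate
16 | 5,6-dimethoxy-2-(2,3,6-trimethoxyphenyl)-4H-chromen-4-one (5,6,2',3',6'-pentamethoxyflavone) | COc1ccc(OC)c(-c2cc(=O)c3c(OC)c(OC)ccc3o2)c1OC | target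

**Totals**
Total step count: 5. Longest linear sequence: 4 steps (steps 1, 2, 3 and 5); step 4 is the one-step branch to the acid.

**Steps most likely to fail**

1. Step 5 (proposed new method). Protonation of the aryl–Pd species (protodecarboxylation of the acid) may outrun insertion into the chromone C2=C3 bond with this di-ortho-substituted aryl group, or the sequence may stall at the saturated adduct. The fallback uses known chemistry, sets out from 9 and 10 and returns at 16. Compound 10 is lithiated as in step 4 to 11 and quenched with iodine to give 2-iodo-1,3,4-trimethoxybenzene F1. Compound 9 is zincated at C2 with the magnesium-free amide base TMPZnCl·LiCl in THF at rt to give (5,6-dimethoxy-4-oxo-4H-chromen-2-yl)zinc chloride F2. Negishi coupling of F2 with F1 (Pd(OAc)2, SPhos, THF, 50 °C) should then form the same C2–C1' bond and give 16.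

2. Step 2. The hindered aryllithium may act as a base towards the acetyl donor (proton transfer in place of addition), returning 3, or the lithiation may be incomplete. The fallback sets out from 3 and returns at 6. Compound 3 is lithiated as before to 4, which is added to acetaldehyde at −78 °C to give 1-[6-(methoxymethoxy)-2,3-dimethoxyphenyl]ethan-1-ol F3 after a water quench. Oxidation of this benzylic alcohol with Dess–Martin periodinane in CH2Cl2 should give 6.

3. Step 3. Condensation at the twisted, di-ortho-substituted acetyl group may be incomplete, or the aminomethylene carbon may be lost hydrolytically in the acid stage, reverting to a methyl ketone. The fallback sets out from 6 and returns at 9. The MOM group is removed first (HCl, MeOH, rt) to give 1-(6-hydroxy-2,3-dimethoxyphenyl)ethan-1-one F4. Claisen formylation with ethyl formate and NaH in THF should give the cyclic hemiacetal 2-hydroxy-5,6-dimethoxychroman-4-one F5, which is dehydrated with HCl in acetic acid to 9.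

**Further compounds**
F1 | step 5 | 2-iodo-1,3,4-trimethoxybenzene | COc1ccc(OC)c(I)c1OC
F2 | step 5 | (5,6-dimethoxy-4-oxo-4H-chromen-2-yl)zinc chloride | COc1ccc2oc([Zn]Cl)cc(=O)c2c1OC
F3 | step 2 | 1-[6-(methoxymethoxy)-2,3-dimethoxyphenyl]ethan-1-ol (racemic) | CC(O)c1c(OCOC)ccc(OC)c1OC
F4 | step 3 | 1-(6-hydroxy-2,3-dimethoxyphenyl)ethan-1-one | CC(=O)c1c(O)ccc(OC)c1OC
F5 | step 3 | 2-hydroxy-5,6-dimethoxychroman-4-one (racemic hemiacetal) | COc1ccc2OC(O)CC(=O)c2c1OC
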